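The bicycle (pyrano[3,4-b]pyran numbering: O1, C2-heptyl, C3H2, C4=O, C4a, C5H2, C6-decyl, O7, C8=O, C8a) is cut at the ring-fusion alkene C4a=C8a and at the C3–C4 bond. The key step exploits that C8a is α to the lactone carbonyl C8 and that, once the alkene exists, C4 is vinylogously acidified by C8=O. A one-pot intramolecular Horner–Wadsworth–Emmons olefination closes lactone ring A, then the 1,3-dithiane-masked acyl anion at C4 displaces chloride at C3 to close ring B. The precursor is an acyclic ester of an (R)-β-hydroxy ketone bearing a 1,3-dithian-2-yl group with an α-alkoxy phosphonoacetic acid carrying an (S)-CH2Cl arm.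

Key step: step 8

Remark: (S)-epichlorohydrin and (R)-1,2-epoxydodecane are taken as purchasable single enantiomers; 6, 7 and 13 are carried as mixtures of epimers at the phosphonate-bearing carbon, which becomes sp2 in step 8.

Step 1
Reactants: 1 tert-butyl 2-(diethoxyphosphoryl)acetate
Product: 2 tert-butyl 2-diazo-2-(diethoxyphosphoryl)acetate
Conditions: p-ABSA (1.2 equiv), DBU (1.5 equiv), MeCN, 0 °C → rt
Reagents that add atoms: 4-acetamidobenzenesulfonyl azide (p-ABSA), CC(=O)Nc1ccc(cc1)S(=O)(=O)N=[N+]=[N-]
Why: Regitz diazo transfer to the doubly activated methylene should give the acceptor/acceptor diazo compound, the sulfonamide being the leaving fragment.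

Step 2
Reactants: 3 (S)-epichlorohydrin; 4 n-hexylmagnesium bromide
Product: 5 (2S)-1-chlorononan-2-ol
Conditions: 4 (1.2 equiv), CuI (10 mol %), THF, −40 → −10 °C; then 1 M HCl
Reagents that add atoms: none
Why: Copper-catalysed Grignard opening of the epoxide at its unsubstituted carbon (SN2) leaves the C–O bond of the stereocentre and the C–Cl bond untouched, so the (S) centre of 3 becomes the (S) carbinol of 5.

Step 3
Reactants: 5 (2S)-1-chlorononan-2-ol; 2 tert-butyl 2-diazo-2-(diethoxyphosphoryl)acetate
Product: 6 tert-butyl 2-{[(2S)-1-chlorononan-2-yl]oxy}-2-(diethoxyphosphoryl)acetate (epimers at C2 of the acetate)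
Conditions: Rh2(OAc)4 (2 mol %), PhMe, 80 °C, slow addition of 2
Reagents that add atoms: none
Why: Rhodium-carbenoid O–H insertion into the secondary alcohol should form the ether C–O bond without touching the carbinol stereocentre; the new phosphonate-bearing centre forms unselectively and is erased later.

Step 4
Reactants: 6 tert-butyl 2-{[(2S)-1-chlorononan-2-yl]oxy}-2-(diethoxyphosphoryl)acetate
Product: 7 2-{[(2S)-1-chlorononan-2-yl]oxy}-2-(diethoxyphosphoryl)acetic acid
Conditions: CF3CO2H/CH2Cl2 (1:4), 0 °C → rt
Reagents that add atoms: none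
Why: Acidolysis of the tert-butyl ester (loss of isobutene) spares the ethyl phosphonate, the ether and the chloride, and avoids a basic carboxylate that could displace chloride to a 1,4-dioxan-2-one.

Step 5
Reactants: 8 (R)-1,2-epoxydodecane
Product: 9 methyl (3R)-3-hydroxytridecanoate
Conditions: CO (40 bar), MeOH, Co2(CO)8 (5 mol %), 3-hydroxypyridine (10 mol %), THF, 60 °C
Reagents that add atoms: carbon monoxide, [C-]#[O+]; methanol, CO
Why: Cobalt-catalysed carbonylative opening of the terminal epoxide (tetracarbonylcobaltate attack at CH2, CO insertion, methanolysis) leaves the C–O bond of the stereocentre intact, so (R) is retained.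

Step 6
Reactants: 9 methyl (3R)-3-hydroxytridecanoate; 10 1,3-dithiane
Product: 12 (3R)-1-(1,3-dithian-2-yl)-3-hydroxytridecan-1-one, via 2-lithio-1,3-dithiane 11 (not isolated)
Conditions: 10 (3.3 equiv), n-BuLi (3.2 equiv), THF, −30 °C; then 9, −78 → −30 °C; AcOH quench at −78 °C
Reagents that add atoms: none
Why: Corey–Seebach acylation of the dithiane anion by the ester should stop at the ketone because the acidic 2-acyl-dithiane product is enolised in the flask (one equivalent each for the hydroxyl, the addition and this enolisation); the stereocentre is not involved.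

Step 7
Reactants: 12 (3R)-1-(1,3-dithian-2-yl)-3-hydroxytridecan-1-one; 7 2-{[(2S)-1-chlorononan-2-yl]oxy}-2-(diethoxyphosphoryl)acetic acid
Product: 13 (3R)-1-(1,3-dithian-2-yl)-1-oxotridecan-3-yl 2-{[(2S)-1-chlorononan-2-yl]oxy}-2-(diethoxyphosphoryl)acetate (epimers at the phosphonate carbon)
Conditions: DCC (1.2 equiv), DMAP (10 mol %), CH2Cl2, 0 °C → rt
Reagents that add atoms: none
Why: Steglich esterification acylates the secondary alcohol with retention, and the weak base DMAP without lithium salts should not trigger olefination or β-elimination.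

Step 8
Reactants: 13 (3R)-1-(1,3-dithian-2-yl)-1-oxotridecan-3-yl 2-{[(2S)-1-chlorononan-2-yl]oxy}-2-(diethoxyphosphoryl)acetate
Product: 15 (2S,6R)-6-decyl-2-heptyl-2,3,5,6-tetrahydro-8H-spiro[pyrano[3,4-b]pyran-4,2'-[1,3]dithian]-8-one (the target with its C4 ketone masked as the spiro-1,3-dithiane), via chloro lactone 14 (not isolated)
Conditions: LiCl (3 equiv), DBU (1.1 equiv), THF, 0 °C → rt; then t-BuOK (2.3 equiv), 0 → 50 °C, same flask
Reagents that add atoms: none
Why: Under LiCl/DBU the lithium-chelated α-alkoxy phosphonoacetate carbanion (C8a) adds to the ketone carbon (C4a) and the oxaphosphetane collapses, an intramolecular Horner–Wadsworth–Emmons olefination of the Masamune–Roush type that closes lactone ring A in 6-exo-trig mode and places the alkoxy arm and the dithianyl group cis on the new C4a=C8a bond. In 14 the dithiane C–H has become γ to the lactone carbonyl, so t-BuOK should give a sulfur-stabilised dienolate, a vinylogous Corey–Seebach acyl-anion equivalent, which displaces chloride at C3 in a 6-(enolendo)-exo-tet alkylation that forms C3–C4 and closes ring B. No stereocentre is formed and neither existing centre is acidic, so (2S) and (6R) are carried through unchanged while the epimeric phosphonate carbon becomes sp2. The step needs olefination to outrun ketone enolisation and β-elimination of the acyloxy group, which selective amine/LiCl deprotonation of the phosphonate and the six-membered transition state should secure. It also needs C-alkylation at the dithiane carbon rather than at C8a or at the enolate oxygen, and deprotonation at the dithiane C–H rather than at C5; the four-membered ring that attack from C8a would require, the soft sulfur-flanked carbon and the acidifying effect of two sulfur atoms should secure these.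

Step 9
Reactants: 15 (2S,6R)-6-decyl-2-heptyl-2,3,5,6-tetrahydro-8H-spiro[pyrano[3,4-b]pyran-4,2'-[1,3]dithian]-8-one
Product: 16 (2S,6R)-6-decyl-2-heptyl-2,3,5,6-tetrahydro-4H,8H-pyrano[3,4-b]pyran-4,8-dione (CNP0087259.1)
Conditions: PhI(OCOCF3)2 (1.5 equiv), MeCN/H2O (9:1), 0 °C → rt
Reagents that add atoms: water, O
Why: Oxidative dithioketal hydrolysis (sulfur activation by the iodane, water capture of the thionium ion) should release the C4 ketone as a stable vinylogous ester without touching either stereocentre.

Compound list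
1 | tert-butyl 2-(diethoxyphosphoryl)acetate | CCOP(=O)(OCC)CC(=O)OC(C)(C)C | starting material
2 | tert-butyl 2-diazo-2-(diethoxyphosphoryl)acetate | CCOP(=O)(OCC)C(=[N+]=[N-])C(=O)OC(C)(C)C | intermediate
3 | (S)-epichlorohydrin | ClC[C@@H]1CO1 | starting material
4 | n-hexylmagnesium bromide | CCCCCC[Mg]Br | starting material
5 | (2S)-1-chlorononan-2-ol | CCCCCCC[C@H](O)CCl | intermediate
6 | tert-butyl 2-{[(2S)-1-chlorononan-2-yl]oxy}-2-(diethoxyphosphoryl)acetate | CCCCCCC[C@@H](CCl)OC(C(=O)OC(C)(C)C)P(=O)(OCC)OCC | intermediate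
7 | 2-{[(2S)-1-chlorononan-2-yl]oxy}-2-(diethoxyphosphoryl)acetic acid | CCCCCCC[C@@H](CCl)OC(C(=O)O)P(=O)(OCC)OCC | intermediate
8 | (R)-1,2-epoxydodecane | CCCCCCCCCC[C@@H]1CO1 | starting material
9 | methyl (3R)-3-hydroxytridecanoate | CCCCCCCCCC[C@@H](O)CC(=O)OC | intermediate
10 | 1,3-dithiane | C1CSCSC1 | starting material
11 | 2-lithio-1,3-dithiane | [Li]C1SCCCS1 | intermediate
12 | (3R)-1-(1,3-dithian-2-yl)-3-hydroxytridecan-1-one | CCCCCCCCCC[C@@H](O)CC(=O)C1SCCCS1 | intermediate
13 | (3R)-1-(1,3-dithian-2-yl)-1-oxotridecan-3-yl 2-{[(2S)-1-chlorononan-2-yl]oxy}-2-(diethoxyphosphoryl)acetate | CCCCCCCCCC[C@H](CC(=O)C1SCCCS1)OC(=O)C(O[C@@H](CCCCCCC)CCl)P(=O)(OCC)OCC | intermediate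
14 | (6R)-3-{[(2S)-1-chlorononan-2-yl]oxy}-6-decyl-4-(1,3-dithian-2-yl)-5,6-dihydro-2H-pyran-2-one | CCCCCCCCCC[C@@H]1CC(C2SCCCS2)=C(O[C@@H](CCCCCCC)CCl)C(=O)O1 | intermediate
15 | (2S,6R)-6-decyl-2-heptyl-2,3,5,6-tetrahydro-8H-spiro[pyrano[3,4-b]pyran-4,2'-[1,3]dithian]-8-one | CCCCCCCCCC[C@@H]1CC2=C(O[C@@H](CCCCCCC)CC23SCCCS3)C(=O)O1 | intermediate
16 | (2S,6R)-6-decyl-2-heptyl-2,3,5,6-tetrahydro-4H,8H-pyrano[3,4-b]pyran-4,8-dione | CCCCCCCCCC[C@@H]1CC2=C(O[C@@H](CCCCCCC)CC2=O)C(=O)O1 | target

Total step count: 9. Longest linear sequence: 6 steps (steps 2, 3, 4, 7, 8, 9).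

Steps most likely to fail

Step 8. The second stage may stall because the delocalised anion displaces the β-alkoxy primary chloride only slowly. It may also divert through deprotonation at C5 with E1cB opening of the lactone, or through O-alkylation of the dienolate. In the first stage, enolisation of the ketone or β-elimination of the acyloxy group may compete with olefination. Fallback: setting out from 13, only the LiCl/DBU olefination would be run and 14 isolated. PhI(OCOCF3)2 in wet MeCN would then unmask the aldehyde (6R)-3-{[(2S)-1-chlorononan-2-yl]oxy}-6-decyl-2-oxo-5,6-dihydro-2H-pyran-4-carbaldehyde F1. NaI in butanone at reflux would give the iodide (6R)-6-decyl-3-{[(2S)-1-iodononan-2-yl]oxy}-2-oxo-5,6-dihydro-2H-pyran-4-carbaldehyde F2. An N-heterocyclic carbene (3-benzyl-5-(2-hydroxyethyl)-4-methylthiazolium chloride 20 mol %, DBU, THF, 60 °C) would close ring B by intramolecular SN2 alkylation of the Breslow intermediate, the acyl-anion umpolung known for chroman-4-ones from 2-(2-haloethoxy)benzaldehydes. This comes back to the route at 16 and makes step 9 unnecessary.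

Step 6. The dithiane anion may act as a base, enolising the ester or inducing retro-aldol cleavage of the β-alkoxide, instead of adding to the carbonyl. Fallback: setting out from 9, aminolysis with MeNH(OMe)·HCl and i-PrMgCl (THF, −20 °C) would give the Weinreb amide (3R)-3-hydroxy-N-methoxy-N-methyltridecanamide F3. Its chelated tetrahedral adduct with 11 (3 equiv, THF, −78 °C) cannot collapse before the quench, and the sequence would come back to the route at 12.

Step 9. The iodane may oxidise the electron-rich enol-ether alkene or oxidise sulfur without C–S cleavage, and the liberated acid may degrade the product. Fallback: setting out from 15, NaIO4 (1 equiv, MeOH/H2O, 0 °C) would give the monosulfoxide (2S,6R)-6-decyl-2-heptyl-2,3,5,6-tetrahydro-8H-spiro[pyrano[3,4-b]pyran-4,2'-[1,3]dithian]-8-one 1'-oxide F4 as a mixture of sulfoxide diastereomers. Mild acid (2 M HCl, THF, rt) would hydrolyse it through the sulfoxide-activated thionium ion, coming back to the route at 16.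

Further compounds
F1 | step 8 | (6R)-3-{[(2S)-1-chlorononan-2-yl]oxy}-6-decyl-2-oxo-5,6-dihydro-2H-pyran-4-carbaldehyde | CCCCCCCCCC[C@@H]1CC(C=O)=C(O[C@@H](CCCCCCC)CCl)C(=O)O1
F2 | step 8 | (6R)-6-decyl-3-{[(2S)-1-iodononan-2-yl]oxy}-2-oxo-5,6-dihydro-2H-pyran-4-carbaldehyde | CCCCCCCCCC[C@@H]1CC(C=O)=C(O[C@@H](CCCCCCC)CI)C(=O)O1
F3 | step 6 | (3R)-3-hydroxy-N-methoxy-N-methyltridecanamide | CCCCCCCCCC[C@@H](O)CC(=O)N(C)OC
F4 | step 9 | (2S,6R)-6-decyl-2-heptyl-2,3,5,6-tetrahydro-8H-spiro[pyrano[3,4-b]pyran-4,2'-[1,3]dithian]-8-one 1'-oxide | CCCCCCCCCC[C@@H]1CC2=C(O[C@@H](CCCCCCC)CC23SCCCS3=O)C(=O)O1
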